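## Structural features

The target (C22H30O5) is an acyclic terpenoid chain carrying three rings joined only by single bonds: a 3-alkylfuran (ring C) at one end, a 2,2,5-trisubstituted oxolane (ring A: O1, C2, C3, C4, C5) in the middle, and a 5,5-disubstituted γ-butyrolactone (ring B) bonded to C5 of ring A through its fully substituted carbon C5′. There are three stereocentres: C5′ (S; methyl, ring-B oxygen) and C5 (R; hydrogen) are adjacent, with an anti arrangement of their two C–O bonds, and C2 (R; fully substituted, methyl plus the ketone chain) lies 1,4 to C5 across O1 with the chain trans to ring B. The chain on C2 is CH2–C(=O)–CH2–C(CH3)=CH–CH2CH2–furyl with an (E)-trisubstituted alkene. The fragile groups sit together: the ketone is β-alkoxy (O1 on C2), so enolisation towards C2 can open ring A by E1cB elimination and scramble C2; it is also β,γ-unsaturated, so acid or base can move the skipped alkene into conjugation; and the 3-alkylfuran does not tolerate strong acid or electrophilic oxidants (ozone, peracids, osmium or ruthenium oxides). The real difficulty is the stereotriad with two fully substituted carbinol carbons, above all the remote quaternary C2, and attaching the labile dienyl ketone chain to C2 without exposing it to later reagents. The key step exploits the fact that C2 (bearing O1, a methyl and a CH2–C(=O) arm) is the adduct of a ketone enol with a five-membered oxocarbenium ion O1=C2; C2 is thus a masked ketal carbon of a γ-hydroxy methyl ketone, and the fully substituted C5′ on C5 is placed to direct the approach to C2.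

## Logic of the disconnections

In one sentence: 25 is made in the last step by adding 22 to the cyclic oxocarbenium ion generated from 10, which forms the quaternary C2 by C–C bond formation under control of C5.

25 ⇒ 10 + 22. The bond cut is C2–CH2 (ring-A quaternary carbon to the methylene α to the ketone); the O1–C2 bond is treated as the C–O bond of a ketal. The β-alkoxy ketone is the retron of a Mukaiyama-type addition. Placing this cut last means that the fragment union, the hardest stereocentre and the labile ketone all appear in the final operation, so no later reagent touches the β,γ-enone or the β-alkoxy ketone. The gain is large: 25 falls into a C10 piece with two stereocentres and an achiral C12 chain. The demand is facial selectivity at C2 relayed from C5, a nucleophile that is exclusively the terminal enol regioisomer, and non-isomerising conditions.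

10 ⇒ 6. The bonds cut are the C5′–O bond of ring B and the hemiketal C–O bonds at C2 (which form spontaneously from a γ-hydroxy ketone). The ring-A oxygen on C5 is recognised as a former epoxide oxygen. The anti relationship of the C5–O and C5′–O bonds corresponds to an (E)-derived epoxide opened by a carboxyl group with inversion at the tertiary carbon. Two adjacent stereocentres and two rings reduce to one trans-epoxide on an open chain. The demand is that the carboxyl group, and not another oxygen nucleophile, opens the epoxide, and at the tertiary carbon.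

6 ⇒ 5. The two C–O bonds of the epoxide are cut. One catalytic asymmetric epoxidation of a trisubstituted (E)-alkene then becomes the only source of chirality in the route. The demand is high enantiofacial selectivity and a geometrically pure alkene.

5 ⇒ 4. The bond cut is the C2–C3 σ-bond of the ester chain (the γ,δ-unsaturated ester retron of a [3,3] rearrangement). This builds the (E)-trisubstituted alkene from a racemic allylic alcohol whose stereocentre is erased. The demand is a chair transition state with the carbinol substituent equatorial.

4 ⇒ 1 + 2 (through 3). The carbinol C–C bond is cut, giving two catalogue chemicals; the ketone travels as a dioxolane.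

22 ⇒ 20 ⇒ 19 ⇒ 18. Deprotonation of the parent ketone would ionise the doubly activated methylene, so the enol double bond must be fixed by construction. The O–Si bond and enol C=C trace back to a C–Br bond at the terminal carbon (20), this to an enol ether (19), and the C(acyl)–CH2(allyl) bond is then cut to an acyl-anion equivalent plus 18. The demand is coupling at the primary allylic terminus with retention of alkene geometry.

18 ⇒ 17 ⇒ 13 + 15 (through 16); 13 ⇒ 11; 15 ⇒ 14. The bond cut is the sp2–sp3 bond between the alkene CH and the ethylene tether to ring C. The (E)-geometry is set by syn carbometalation of an alkyne (11 to 13) and carried through a stereoretentive cross-coupling. The furan enters as a simple vinyl derivative.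

## Other disconnections considered

Alternative 1: (the first that comes to mind) Cut O1–C5 of ring A and the lactone C–O bond. The forward key step is acid-catalysed 5-exo opening of a trisubstituted (S,S)-epoxide by a pre-formed tertiary alcohol, as in hydroxy-epoxide A1 (ethyl 3-[(2S,3S)-3-[(3R)-3-hydroxy-3-methylpent-4-en-1-yl]-2-methyloxiran-2-yl]propanoate), followed by lactonisation to the vinyl-oxolane lactone A2. The chosen plan is preferred for three reasons. A1 needs two independent asymmetric operations (tertiary carbinol and epoxide). The ring closure must choose 5-exo at the secondary carbon over 6-endo at the tertiary carbon under acid. A2 still lacks the whole ketone chain: its vinyl group must become a CH2–CHO arm, and a five-carbon allyl nucleophile would add with allylic transposition, so several redox and adjustment steps follow on the fully assembled, fragile core.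

Alternative 2: Cut both C–C bonds at the ketone carbon. The forward key step is a three-component dithiane linchpin coupling with silyl migration: a 2-silyl-1,3-dithiane anion opens the 2,2-disubstituted epoxide A3, and the relayed anion is alkylated by 18 to give A4. The connectivity around the ketone is made in one operation, but no stereocentre is set. A3 must be made enantiopure separately, ring A still has to be closed in the conventional mode, the ester α-protons are not compatible with the lithiated dithiane without extra protection, and the thioketal must be removed with thiophilic or oxidising reagents in the presence of the furan and the skipped alkene.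

Alternative 3: Cut O1–C2. The forward key step is intramolecular oxa-Michael addition of the C5 hydroxyl of A5 to a β-methyl enone. The two carbon substituents on the new quaternary C2 (methyl and CH2–acyl) differ little in size, so neither kinetic nor thermodynamic control should favour the trans isomer clearly. The addition is reversible, and the base or acid needed would be expected to pull the second, skipped alkene into conjugation to give a cross-conjugated dienone and erode its (E)-geometry.

Key step: step 12

Assumption: 1, 2, 11, 14, the D-fructose-derived Shi ketone, 9-BBN and tributyl(1-ethoxyvinyl)stannane are taken as catalogue chemicals; the Shi ketone is taken to give the (R,R)-epoxide from this (E)-trisubstituted alkene, as it does for simple trans- and trisubstituted alkenes.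

## Steps

Step 1
Reactants: 1 2-(2-bromoethyl)-2-methyl-1,3-dioxolane; 2 methacrolein
Product: 4 2-methyl-5-(2-methyl-1,3-dioxolan-2-yl)pent-1-en-3-ol (racemic), via Grignard reagent 3 (not isolated)
Conditions: Mg, THF, 25–30 °C; then 2, THF, −78 to 0 °C; aq. NH4Cl
Reagents that add atoms: none
Why: Grignard formation from the primary bromide (the dioxolane masks the ketone) and 1,2-addition of the hard nucleophile to the enal; the new carbinol centre is racemic and is erased in step 2.

Step 2
Reactants: 4 2-methyl-5-(2-methyl-1,3-dioxolan-2-yl)pent-1-en-3-ol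
Product: 5 ethyl (4E)-4-methyl-7-(2-methyl-1,3-dioxolan-2-yl)hept-4-enoate
Conditions: MeC(OEt)3, EtCO2H (cat.), 140 °C, distil off EtOH
Reagents that add atoms: triethyl orthoacetate, CCOC(C)(OCC)OCC
Why: Johnson–Claisen rearrangement; the ketene acetal rearranges through a chair transition state with the carbinol substituent equatorial, which should give the (E)-trisubstituted alkene and removes the racemic centre; the dioxolane should survive the weak acid under anhydrous conditions.

Step 3
Reactants: 5 ethyl (4E)-4-methyl-7-(2-methyl-1,3-dioxolan-2-yl)hept-4-enoate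
Product: 6 ethyl 3-[(2R,3R)-2-methyl-3-[2-(2-methyl-1,3-dioxolan-2-yl)ethyl]oxiran-2-yl]propanoate
Conditions: D-fructose-derived Shi ketone (0.3 equiv), KHSO5 (as 2KHSO5·KHSO4·K2SO4), K2CO3, Bu4NHSO4, MeCN/dimethoxymethane–aq. Na2B4O7/Na2EDTA (pH 10.5), 0 °C
Reagents that add atoms: potassium peroxymonosulfate, [K+].[O-]S(=O)(=O)OO
Why: Shi asymmetric epoxidation; (E)-trisubstituted alkenes are the best substrate class, and the dioxirane should deliver oxygen through the spiro transition state to the face giving the (R,R)-epoxide, while ester and ketal are inert at this pH. This single catalytic event is the source of all three stereocentres of 25.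

Step 4
Reactants: 6 ethyl 3-[(2R,3R)-2-methyl-3-[2-(2-methyl-1,3-dioxolan-2-yl)ethyl]oxiran-2-yl]propanoate
Product: 10 (5S)-5-[(2R)-5-hydroxy-5-methyloxolan-2-yl]-5-methyloxolan-2-one (anomeric mixture), via epoxy acid 7 (not isolated), via hydroxy lactone ketal 8 (not isolated), via hydroxy ketone 9 (not isolated)
Conditions: LiOH·H2O, THF/H2O, 0 °C to rt; then 1 M H2SO4 to pH 1, THF/H2O, rt
Reagents that add atoms: lithium hydroxide, [Li+].[OH-]; water, O
Why: Saponification should leave the hindered epoxide intact; on acidification the γ,δ-epoxy acid lactonises by 5-exo-tet attack of the carboxyl oxygen on the tertiary epoxide carbon with inversion (C5′ becomes S) while the epoxide oxygen stays on the secondary carbon with retention (C5 stays R). The stronger acid then hydrolyses the dioxolane, and the γ-hydroxy ketone closes to the cyclic hemiketal.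

Step 5
Reactants: 11 prop-2-yn-1-ol
Product: 13 (2E)-3-iodo-2-methylprop-2-en-1-ol, via alkenylalane 12 (not isolated)
Conditions: AlMe3 (3 equiv), Cp2ZrCl2 (0.25 equiv), CH2Cl2, 0 °C to rt; then I2, THF, −30 to 0 °C; aq. K2CO3
Reagents that add atoms: trimethylaluminium, C[Al](C)C; iodine, II
Why: Zirconium-catalysed (Negishi) carboalumination adds methyl and aluminium syn across the alkyne with methyl on the internal carbon; iodinolysis of the C–Al bond with retention gives the (E)-iodide.

Step 6
Reactants: 14 furan-3-carbaldehyde
Product: 15 3-ethenylfuran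
Conditions: Ph3PCH3Br, KOtBu, Et2O, 0 °C to rt; used as a dried ethereal solution
Reagents that add atoms: methyltriphenylphosphonium bromide, C[P+](c1ccccc1)(c1ccccc1)c1ccccc1.[Br-]
Why: Wittig methylenation of a non-enolisable aldehyde; the volatile product is carried forward in solution.

Step 7
Reactants: 15 3-ethenylfuran; 13 (2E)-3-iodo-2-methylprop-2-en-1-ol
Product: 17 (2E)-5-(furan-3-yl)-2-methylpent-2-en-1-ol, via alkylborane 16 (not isolated)
Conditions: 9-BBN, THF, 0 °C to rt; then 13, PdCl2(dppf) (5 mol %), AsPh3, Cs2CO3, DMF/H2O, rt
Reagents that add atoms: none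
Why: Anti-Markovnikov hydroboration of the vinyl group followed by B-alkyl Suzuki–Miyaura coupling, which proceeds with retention of the alkenyl iodide geometry and tolerates the free hydroxyl.

Step 8
Reactants: 17 (2E)-5-(furan-3-yl)-2-methylpent-2-en-1-ol
Product: 18 3-[(3E)-5-bromo-4-methylpent-3-en-1-yl]furan
Conditions: CBr4, PPh3, CH2Cl2, 0 °C; used without storage
Reagents that add atoms: carbon tetrabromide, BrC(Br)(Br)Br
Why: Appel bromination; SN2 displacement at the primary allylic carbon under neutral conditions should preserve both the furan and the alkene geometry.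

Step 9
Reactants: 18 3-[(3E)-5-bromo-4-methylpent-3-en-1-yl]furan
Product: 19 3-[(3E)-6-ethoxy-4-methylhepta-3,6-dien-1-yl]furan
Conditions: Bu3SnC(OEt)=CH2, Pd2(dba)3 (2.5 mol %), tri(2-furyl)phosphine, THF, 50 °C; filtration through basic alumina
Reagents that add atoms: tributyl(1-ethoxyvinyl)stannane, CCCC[Sn](CCCC)(CCCC)C(=C)OCC
Why: Stille coupling; zerovalent palladium gives a syn π-allyl complex, and reductive elimination at the less hindered primary terminus should keep the (E)-alkene. The 1-ethoxyvinyl group is an acetyl-anion equivalent that fixes the position of the later enol double bond.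

Step 10
Reactants: 19 3-[(3E)-6-ethoxy-4-methylhepta-3,6-dien-1-yl]furan
Product: 20 (4E)-1-bromo-7-(furan-3-yl)-4-methylhept-4-en-2-one
Conditions: NBS (1.0 equiv), NaHCO3, THF/H2O (4:1), −20 to 0 °C
Reagents that add atoms: N-bromosuccinimide, O=C1CCC(=O)N1Br; water, O
Why: Electrophilic bromination of the enol ether, the most nucleophilic π-system present (well ahead of the furan and the trisubstituted alkene), followed by hydrolysis of the α-bromo oxocarbenium ion; bromine ends up only on the terminal carbon.

Step 11
Reactants: 20 (4E)-1-bromo-7-(furan-3-yl)-4-methylhept-4-en-2-one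
Product: 22 {[(4E)-7-(furan-3-yl)-4-methylhepta-1,4-dien-2-yl]oxy}trimethylsilane, via zinc enolate 21 (not isolated)
Conditions: Zn dust (activated), Me3SiCl, TMEDA, Et2O, 0 °C to rt; filtration, no aqueous work-up
Reagents that add atoms: chlorotrimethylsilane, C[Si](C)(C)Cl
Why: Reformatsky-type zinc insertion into the C–Br bond gives an enolate whose double bond is fixed at the former C–Br carbon, and O-silylation in situ gives the terminal silyl enol ether regiospecifically; no deprotonation occurs, so the doubly activated methylene between carbonyl and alkene is never ionised.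

Step 12
Reactants: 10 (5S)-5-[(2R)-5-hydroxy-5-methyloxolan-2-yl]-5-methyloxolan-2-one; 22 {[(4E)-7-(furan-3-yl)-4-methylhepta-1,4-dien-2-yl]oxy}trimethylsilane
Product: 25 (5S)-5-[(2R,5R)-5-[(4E)-7-(furan-3-yl)-4-methyl-2-oxohept-4-en-1-yl]-5-methyloxolan-2-yl]-5-methyloxolan-2-one (CNP0156092.1), via silylated hemiketal 23 (not isolated), via oxocarbenium triflate 24 (not isolated)
Conditions: TMSOTf (2.2 equiv), 2,6-di-tert-butyl-4-methylpyridine (1.2 equiv), CH2Cl2, −78 °C; then 22 (1.3 equiv), −78 to −40 °C; aq. NaHCO3
Reagents that add atoms: none
Why: TMSOTf with the hindered proton trap silylates the hemiketal hydroxyl of 10 (23), and a second equivalent ionises it to the ketone-derived five-membered oxocarbenium ion 24; any open hydroxy-ketone form reaches the same ion by 5-exo-trig attack of the C5 oxygen on the activated ketone, so ring A is retained or closed in that mode. The terminal carbon of 22 then adds to C2 and loss of the silyl group gives the β-alkoxy ketone directly: a Mukaiyama-type addition of a silyl enol ether to a cyclic oxocarbenium ion, the reaction type used for C-glycosylation of ketose hemiketals and for 2,2,5-trisubstituted oxolanes from γ-lactols. The new stereocentre C2 is controlled by C5: the nucleophile should approach the planar O1=C2 unit anti to the C5 substituent, here a fully substituted carbon (methyl, ring methylene, acyloxy oxygen) that shields the syn face, which places the ketone chain trans to ring B and the methyl cis, that is (2R). Chemoselectivity is needed for the enol silane over the furan and the trisubstituted alkene, and should be secured because the silyl enol ether is by far the most nucleophilic π-system. Regiochemistry of the enol component is fixed by the structure of 22, not by conditions. The proton trap should prevent acid-induced loss of 22 and migration of the β,γ-alkene, and the low temperature should suppress proton loss from 24 and E1cB reopening of the product. C5 and C5′ are not touched.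

## Compound list

1 | 2-(2-bromoethyl)-2-methyl-1,3-dioxolane | CC1(CCBr)OCCO1 | starting material
2 | methacrolein (2-methylprop-2-enal) | CC(=C)C=O | starting material
3 | [2-(2-methyl-1,3-dioxolan-2-yl)ethyl]magnesium bromide | CC1(CC[Mg]Br)OCCO1 | intermediate
4 | 2-methyl-5-(2-methyl-1,3-dioxolan-2-yl)pent-1-en-3-ol (racemic) | CC(=C)C(O)CCC1(C)OCCO1 | intermediate
5 | ethyl (4E)-4-methyl-7-(2-methyl-1,3-dioxolan-2-yl)hept-4-enoate | CCOC(=O)CC/C(C)=C/CCC1(C)OCCO1 | intermediate
6 | ethyl 3-[(2R,3R)-2-methyl-3-[2-(2-methyl-1,3-dioxolan-2-yl)ethyl]oxiran-2-yl]propanoate | CCOC(=O)CC[C@@]1(C)O[C@@H]1CCC2(C)OCCO2 | intermediate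
7 | 3-[(2R,3R)-2-methyl-3-[2-(2-methyl-1,3-dioxolan-2-yl)ethyl]oxiran-2-yl]propanoic acid | OC(=O)CC[C@@]1(C)O[C@@H]1CCC2(C)OCCO2 | intermediate
8 | (5S)-5-[(1R)-1-hydroxy-3-(2-methyl-1,3-dioxolan-2-yl)propyl]-5-methyloxolan-2-one | CC1(CC[C@@H](O)[C@]2(C)CCC(=O)O2)OCCO1 | intermediate
9 | (5S)-5-[(1R)-1-hydroxy-4-oxopentyl]-5-methyloxolan-2-one | CC(=O)CC[C@@H](O)[C@]1(C)CCC(=O)O1 | intermediate
10 | (5S)-5-[(2R)-5-hydroxy-5-methyloxolan-2-yl]-5-methyloxolan-2-one (anomeric mixture) | CC1(O)CC[C@H]([C@]2(C)CCC(=O)O2)O1 | intermediate
11 | prop-2-yn-1-ol | C#CCO | starting material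
12 | [(1E)-3-(dimethylalumanyloxy)-2-methylprop-1-en-1-yl]dimethylalumane | C[Al](C)OC/C(C)=C/[Al](C)C | intermediate
13 | (2E)-3-iodo-2-methylprop-2-en-1-ol | OC/C(C)=C/I | intermediate
14 | furan-3-carbaldehyde | O=Cc1ccoc1 | starting material
15 | 3-ethenylfuran | C=Cc1ccoc1 | intermediate
16 | 9-[2-(furan-3-yl)ethyl]-9-borabicyclo[3.3.1]nonane | C(Cc1ccoc1)B1C2CCCC1CCC2 | intermediate
17 | (2E)-5-(furan-3-yl)-2-methylpent-2-en-1-ol | OC/C(C)=C/CCc1ccoc1 | intermediate
18 | 3-[(3E)-5-bromo-4-methylpent-3-en-1-yl]furan | BrC/C(C)=C/CCc1ccoc1 | intermediate
19 | 3-[(3E)-6-ethoxy-4-methylhepta-3,6-dien-1-yl]furan | CCOC(=C)C/C(C)=C/CCc1ccoc1 | intermediate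
20 | (4E)-1-bromo-7-(furan-3-yl)-4-methylhept-4-en-2-one | BrCC(=O)C/C(C)=C/CCc1ccoc1 | intermediate
21 | bromo{[(4E)-7-(furan-3-yl)-4-methylhepta-1,4-dien-2-yl]oxy}zinc | Br[Zn]OC(=C)C/C(C)=C/CCc1ccoc1 | intermediate
22 | {[(4E)-7-(furan-3-yl)-4-methylhepta-1,4-dien-2-yl]oxy}trimethylsilane | C[Si](C)(C)OC(=C)C/C(C)=C/CCc1ccoc1 | intermediate
23 | (5S)-5-methyl-5-[(2R)-5-methyl-5-(trimethylsilyloxy)oxolan-2-yl]oxolan-2-one | CC1(O[Si](C)(C)C)CC[C@H]([C@]2(C)CCC(=O)O2)O1 | intermediate
24 | (2R)-5-methyl-2-[(2S)-2-methyl-5-oxooxolan-2-yl]-3,4-dihydro-2H-furan-1-ium trifluoromethanesulfonate | CC1=[O+][C@@H]([C@]2(C)CCC(=O)O2)CC1.[O-]S(=O)(=O)C(F)(F)F | intermediate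
25 | (5S)-5-[(2R,5R)-5-[(4E)-7-(furan-3-yl)-4-methyl-2-oxohept-4-en-1-yl]-5-methyloxolan-2-yl]-5-methyloxolan-2-one | C/C(=C\CCc1ccoc1)CC(=O)C[C@@]1(C)CC[C@H]([C@]2(C)CCC(=O)O2)O1 | target

## Step count and risks

Total step count: 12. Longest linear sequence: 7 steps (5 or 6, then 7, 8, 9, 10, 11, 12); the core branch (1, 2, 3, 4, 12) has 5.

Step 12 (key step). The most likely failure is incomplete discrimination between the two faces of 24, together with proton loss from 24 to the cyclic enol ether. A fully substituted cationic carbon must be joined to a long, acid-labile enol silane, and the directing C5 substituent is one atom removed from the reacting carbon, so the bias is purely steric. The fallback makes the quaternary centre with a small, acid-stable π-nucleophile used in large excess and moves the fragment union to the acyl–CH2 bond; it sets out from 10 (and uses 17) and comes back at 25. Allyltrimethylsilane with catalytic TMSOTf in CH2Cl2 at −78 °C should convert 10 into (5S)-5-methyl-5-[(2R,5R)-5-methyl-5-(prop-2-en-1-yl)oxolan-2-yl]oxolan-2-one F1, where a minor C2 epimer can be removed on a simple intermediate. Ozonolysis with PPh3 work-up (no furan or second alkene is present yet) gives 2-[(2R,5R)-2-methyl-5-[(2S)-2-methyl-5-oxooxolan-2-yl]oxolan-2-yl]acetaldehyde F2. Separately, 17 with MsCl, LiCl and 2,4,6-collidine gives 3-[(3E)-5-chloro-4-methylpent-3-en-1-yl]furan F3, which with activated barium (from BaI2 and lithium biphenylide, THF, −78 °C) gives [(2E)-5-(furan-3-yl)-2-methylpent-2-en-1-yl]barium chloride F4. Allylbarium reagents add to aldehydes at the α-carbon with retention of alkene geometry, so F4 and F2 should give the linear alcohol (5S)-5-[(2R,5R)-5-[(4E)-7-(furan-3-yl)-2-hydroxy-4-methylhept-4-en-1-yl]-5-methyloxolan-2-yl]-5-methyloxolan-2-one F5 as carbinol epimers. Dess–Martin oxidation buffered with NaHCO3 then returns to 25.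

Step 11. The most likely failure is loss of regiochemical integrity, by proton transfer within the zinc enolate towards the doubly activated methylene (giving the conjugated dienol silane) or by reductive debromination to the methyl ketone. The fallback fixes the enol double bond by Markovnikov addition to a terminal alkyne; it sets out from 18, comes back at 22, and bypasses steps 9 and 10. Ethynylmagnesium bromide with catalytic CuBr·SMe2 should give the skipped enyne 3-[(3E)-4-methylhept-3-en-6-yn-1-yl]furan F6. Acetic acid with [RuCl2(p-cymene)]2, tri(2-furyl)phosphine and Na2CO3 in toluene should add to the internal alkyne carbon to give (4E)-7-(furan-3-yl)-4-methylhepta-1,4-dien-2-yl acetate F7. Cleavage with two equivalents of MeLi gives lithium (4E)-7-(furan-3-yl)-4-methylhepta-1,4-dien-2-olate F8 without any C–H deprotonation, and Me3SiCl quench gives 22.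

Step 4. The most likely failure is competition of other oxygen nucleophiles with the carboxyl group during the acid treatment: the dioxolane oxygen attacking the secondary epoxide carbon, or water. This would give material of the opposite enantiomeric series or diols and lower the optical purity of 10. The fallback removes the internal competitor before the epoxide exists; it sets out from 5 and comes back at 10, replacing steps 3 and 4. PPTS in wet acetone gives ethyl (4E)-4-methyl-8-oxonon-4-enoate F9. Shi epoxidation as in step 3 gives ethyl 3-[(2R,3R)-2-methyl-3-(3-oxobutyl)oxiran-2-yl]propanoate F10. LiOH followed by buffering with NaH2PO4 gives 3-[(2R,3R)-2-methyl-3-(3-oxobutyl)oxiran-2-yl]propanoic acid F11, which with catalytic camphorsulfonic acid in dry CH2Cl2 should lactonise and close to 10 under conditions where only the carboxyl group can reach the tertiary epoxide carbon in a 5-exo mode.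

Step 7. The most likely failure is slow transmetalation and protodeboronation of 16, with evaporation losses of the volatile 15, leaving 13 unconverted. The fallback joins the furan through a C(sp3)–C(sp3) bond with allylic transposition; it sets out from 14 and comes back at 17. NaBH4 gives furan-3-ylmethanol F12; MsCl, LiCl and 2,4,6-collidine give 3-(chloromethyl)furan F13; Mg in THF gives (furan-3-ylmethyl)magnesium chloride F14. Copper-catalysed SN2′ opening of 2-methyl-2-vinyloxirane (CuI, THF, −30 °C) should give 17 with predominantly (E) geometry; any (Z) isomer would have to be removed at 17.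

## Further compounds

F1 | step 12 | (5S)-5-methyl-5-[(2R,5R)-5-methyl-5-(prop-2-en-1-yl)oxolan-2-yl]oxolan-2-one | C=CC[C@@]1(C)CC[C@H]([C@]2(C)CCC(=O)O2)O1
F2 | step 12 | 2-[(2R,5R)-2-methyl-5-[(2S)-2-methyl-5-oxooxolan-2-yl]oxolan-2-yl]acetaldehyde | O=CC[C@@]1(C)CC[C@H]([C@]2(C)CCC(=O)O2)O1
F3 | step 12 | 3-[(3E)-5-chloro-4-methylpent-3-en-1-yl]furan | ClC/C(C)=C/CCc1ccoc1
F4 | step 12 | [(2E)-5-(furan-3-yl)-2-methylpent-2-en-1-yl]barium chloride | Cl[Ba]C/C(C)=C/CCc1ccoc1
F5 | step 12 | (5S)-5-[(2R,5R)-5-[(4E)-7-(furan-3-yl)-2-hydroxy-4-methylhept-4-en-1-yl]-5-methyloxolan-2-yl]-5-methyloxolan-2-one (carbinol epimers) | C/C(=C\CCc1ccoc1)CC(O)C[C@@]1(C)CC[C@H]([C@]2(C)CCC(=O)O2)O1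
F6 | step 11 | 3-[(3E)-4-methylhept-3-en-6-yn-1-yl]furan | C#CC/C(C)=C/CCc1ccoc1
F7 | step 11 | (4E)-7-(furan-3-yl)-4-methylhepta-1,4-dien-2-yl acetate | CC(=O)OC(=C)C/C(C)=C/CCc1ccoc1
F8 | step 11 | lithium (4E)-7-(furan-3-yl)-4-methylhepta-1,4-dien-2-olate | [Li]OC(=C)C/C(C)=C/CCc1ccoc1
F9 | step 4 | ethyl (4E)-4-methyl-8-oxonon-4-enoate | CCOC(=O)CC/C(C)=C/CCC(C)=O
F10 | step 4 | ethyl 3-[(2R,3R)-2-methyl-3-(3-oxobutyl)oxiran-2-yl]propanoate | CCOC(=O)CC[C@@]1(C)O[C@@H]1CCC(C)=O
F11 | step 4 | 3-[(2R,3R)-2-methyl-3-(3-oxobutyl)oxiran-2-yl]propanoic acid | OC(=O)CC[C@@]1(C)O[C@@H]1CCC(C)=O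
F12 | step 7 | furan-3-ylmethanol | OCc1ccoc1
F13 | step 7 | 3-(chloromethyl)furan | ClCc1ccoc1
F14 | step 7 | (furan-3-ylmethyl)magnesium chloride | Cl[Mg]Cc1ccoc1
A1 | alternative 1 | ethyl 3-[(2S,3S)-3-[(3R)-3-hydroxy-3-methylpent-4-en-1-yl]-2-methyloxiran-2-yl]propanoate | C=C[C@@](O)(C)CC[C@@H]1O[C@@]1(C)CCC(=O)OCC
A2 | alternative 1 | (5S)-5-[(2R,5R)-5-ethenyl-5-methyloxolan-2-yl]-5-methyloxolan-2-one | C=C[C@@]1(C)CC[C@H]([C@]2(C)CCC(=O)O2)O1
A3 | alternative 2 | tert-butyl (4E)-4-methyl-7-[(2R)-2-methyloxiran-2-yl]hept-4-enoate | CC(C)(C)OC(=O)CC/C(C)=C/CC[C@]1(C)CO1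
A4 | alternative 2 | tert-butyl (4E,8R)-8-[(tert-butyldimethylsilyl)oxy]-9-{2-[(2E)-5-(furan-3-yl)-2-methylpent-2-en-1-yl]-1,3-dithian-2-yl}-4,8-dimethylnon-4-enoate | CC(C)(C)OC(=O)CC/C(C)=C/CC[C@@](C)(O[Si](C)(C)C(C)(C)C)CC1(C/C(C)=C/CCc2ccoc2)SCCCS1
A5 | alternative 3 | (5S)-5-[(1R,4E,8E)-11-(furan-3-yl)-1-hydroxy-4,8-dimethyl-6-oxoundeca-4,8-dien-1-yl]-5-methyloxolan-2-one | C/C(=C\CCc1ccoc1)CC(=O)/C=C(\C)CC[C@@H](O)[C@]1(C)CCC(=O)O1
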